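The bicyclo[3.3.1]nonane is cut at C5–C6 and at the bond between C7 and its prenyl CH2. This leads back to a monocyclic, dearomatized acylphloroglucinol (ring B: C1–C5, C9) whose quaternary C1 carries C8 (methyl, homoprenyl) and, on C8, a 1-(phenylsulfonyl)vinyl group, C7(=C6H2). The key step exploits that the enolate carbon C5 lies within six-ring reach of the unsubstituted terminus C6 and that C7 then becomes a sulfonyl carbanion site. One flask closes ring A (C1, C8, C7, C6, C5, C9), makes C5 quaternary and prenylates C7. Cutting out the sulfone afterwards sets the endo C7 prenyl group; C1 and C8 stem from a stereospecific dearomative Claisen rearrangement.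

Key step: step 11

Remark on the chemistry: tri- and tetracarbonyl compounds are drawn as one enol tautomer. Core numbers C1–C9 denote the same atoms in all compounds. CIP descriptors refer to the tautomers drawn, and the target is (1S,5S,7S,8R).

Design points built into the steps:
- **Catechol protection.** The catechol is carried as triisopropylsilyl ethers. An aryl silyl ether para to the ketone must survive phenoxides, DBU and LiN(i-Pr)2, and smaller silyl groups should not. The groups go on before the ketone is made, so neither a Lewis acid nor hydroxide meets them.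
- **Alkene geometry sets C8.** A chair Claisen array needs CH3 cis to the CH2O carbon (C6) and homoprenyl cis to the sulfonyl group, which is the (Z)-alkene. Condensations of the methyl ketone would give E/Z mixtures, so the alkene is made by syn-carbometalation.
- **Ether formation.** The aryl allyl ether is made under neutral Mitsunobu conditions. Phenoxide plus allylic halide risks carbon alkylation that joins C1 to C6.
- **Absolute configuration.** The ether is achiral and has no chelating site for a chiral catalyst. The absolute configuration is therefore secured by separating the enantiomers of the first chiral compound.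
- **Base in the ring closure.** The closure is run with less than one equivalent of a weak base, because a strong base in excess would favour the open dianion. The amide base is then dosed for the enol proton plus C7–H.
- **Sulfone removal.** The step passes through a tertiary C7 radical that is a hex-5-enyl radical relative to the C8 homoprenyl alkene. A fast hydrogen-atom donor is therefore present.

Step 1
Reactants: 1 phloroglucinol
Product: 2 1,3,5-tris(methoxymethoxy)benzene
Conditions: NaH, MOMCl, DMF, 0 °C → rt
Reagents that add atoms: chloromethyl methyl ether, COCCl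
Why: Williamson-type O-alkylation, in which the hard chloromethyl ether attacks the phenoxide oxygens rather than the ring carbons, and the three acetal groups later direct the lithiation.

Step 2
Reactants: 3 methyl 3,4-dihydroxybenzoate
Product: 4 methyl 3,4-bis(triisopropylsilyloxy)benzoate
Conditions: TIPSCl, imidazole, DMF, rt → 40 °C
Reagents that add atoms: triisopropylsilyl chloride, CC(C)[Si](Cl)(C(C)C)C(C)C
Why: Imidazole-promoted silylation of phenols, with a bulky silyl group that withstands the later phenoxide, amidine and amide bases and leaves with fluoride at the end.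

Step 3
Reactants: 2 1,3,5-tris(methoxymethoxy)benzene; 4 methyl 3,4-bis(triisopropylsilyloxy)benzoate
Product: 7 [3,4-bis(triisopropylsilyloxy)phenyl](2,4,6-trihydroxyphenyl)methanone, via aryllithium 5 (not isolated), via tris-MOM ketone 6 (not isolated)
Conditions: 2, n-BuLi, THF, 0 °C; 4, −78 → 0 °C; then HCl (3 M in MeOH), 45 °C
Reagents that add atoms: none
Why: Directed ortho-lithiation between two OMOM groups, acyl substitution on the ester (the chelated adduct and the very hindered ketone should take up no second aryllithium), then acid-catalysed acetal exchange with methanol, which removes the MOM groups while aryl triisopropylsilyl ethers resist dilute acid.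

Step 4
Reactants: 7 [3,4-bis(triisopropylsilyloxy)phenyl](2,4,6-trihydroxyphenyl)methanone; 8 prenyl bromide
Product: 9 [3,4-bis(triisopropylsilyloxy)phenyl][2,4,6-trihydroxy-3,5-bis(3-methylbut-2-enyl)phenyl]methanone
Conditions: NaH (2.1 equiv), toluene, 0 °C; 8 (2.1 equiv), 0 °C → rt
Reagents that add atoms: none
Why: C-alkylation of an ambident phenoxide, in which tight sodium ion pairs in a non-polar medium and the high carbon nucleophilicity of the acylphloroglucinol send both prenyl groups to the two free ring carbons, and hydroxide, which would attack the silyl ethers, is avoided.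

Step 5
Reactants: 10 6-methylhept-5-en-2-one
Product: 13 (6-methylhept-5-en-1-ynyl) phenyl sulfide, via enol phosphate 11 (not isolated), via lithium acetylide 12 (not isolated)
Conditions: LiN(i-Pr)2 (1.05 equiv), THF, −78 °C; ClP(O)(OEt)2, −78 °C → rt; LiN(i-Pr)2 (2.3 equiv), −78 °C → rt; PhSSPh, −78 °C → rt
Reagents that add atoms: diphenyl disulfide, c1ccc(cc1)SSc1ccccc1; diethyl chlorophosphate, CCOP(=O)(Cl)OCC (its atoms stay only in 11)
Why: Kinetic enolisation at the methyl group, O-phosphorylation and base-induced elimination (methyl ketone to alkyne by way of the enol phosphate) give the acetylide, which is sulfenylated in the same flask so that the volatile alkyne need not be isolated.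

Step 6
Reactants: 13 (6-methylhept-5-en-1-ynyl) phenyl sulfide
Product: 14 (6-methylhept-5-en-1-ynyl) phenyl sulfone
Conditions: (NH4)6Mo7O24·4H2O (10 mol %), 30% H2O2, EtOH, 0 °C → rt
Reagents that add atoms: hydrogen peroxide, OO
Why: Peroxomolybdate-catalysed oxidation of a sulfide to the sulfone, a system that is routinely selective for sulfur over isolated trisubstituted alkenes.

Step 7
Reactants: 14 (6-methylhept-5-en-1-ynyl) phenyl sulfone
Product: 16 (Z)-3,7-dimethyl-2-(phenylsulfonyl)octa-2,6-dien-1-ol, via alkenylmagnesium bromide 15 (not isolated)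
Conditions: MeMgBr, CuBr·SMe2 (10 mol %), THF, −40 °C; CH2O gas (from paraformaldehyde), −40 → 0 °C; aq NH4Cl
Reagents that add atoms: methylmagnesium bromide, C[Mg]Br; formaldehyde, C=O
Why: Copper-catalysed syn-carbomagnesiation of an alkynyl sulfone (methyl to the beta carbon, magnesium alpha to sulfur) followed by hydroxymethylation of the alkenyl Grignard reagent with retention places CH3 cis to CH2OH, which is the (Z)-alkene that later encodes C8.

Step 8
Reactants: 9 [3,4-bis(triisopropylsilyloxy)phenyl][2,4,6-trihydroxy-3,5-bis(3-methylbut-2-enyl)phenyl]methanone; 16 (Z)-3,7-dimethyl-2-(phenylsulfonyl)octa-2,6-dien-1-ol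
Product: 17 [3,4-bis(triisopropylsilyloxy)phenyl]{4-[(Z)-3,7-dimethyl-2-(phenylsulfonyl)octa-2,6-dienyloxy]-2,6-dihydroxy-3,5-bis(3-methylbut-2-enyl)phenyl}methanone
Conditions: PPh3, DIAD, toluene, 0 °C → rt
Reagents that add atoms: none
Why: Mitsunobu etherification, in which the para hydroxyl is the most acidic one and the only one not hydrogen-bonded to the ketone, and the neutral medium avoids both carbon alkylation of the ring and base-induced isomerisation of the vinyl sulfone.

Step 9
Reactants: 17 the para aryl (Z)-2-sulfonylallyl ether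
Product: 18 racemic 2-[3,4-bis(triisopropylsilyloxy)benzoyl]-6-[3,7-dimethyl-2-(phenylsulfonyl)octa-1,6-dien-3-yl]-3,5-dihydroxy-4,6-bis(3-methylbut-2-enyl)cyclohexa-2,4-dien-1-one (relative configuration C1 S*/C8 S*)
Conditions: toluene, 110 °C, sealed tube, Ar
Reagents that add atoms: none
Why: Dearomative ortho-Claisen rearrangement, in which C8 bonds to the prenyl-bearing ortho carbon C1 and the dienone rests as its stable enol; the chair array, enforced because a boat would push the sulfonyl group over the ring, translates the (Z)-geometry into the required relative configuration of C1 and C8 (racemic, since the two faces at each ortho carbon of achiral 17 are enantiotopic), while the sulfonyl group accelerates the shift and blocks ionisation of the allyl ether.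

Step 10
Reactants: 18 the racemic dearomatized acylphloroglucinol
Product: 19 (C1 S, C8 S)-2-[3,4-bis(triisopropylsilyloxy)benzoyl]-6-[3,7-dimethyl-2-(phenylsulfonyl)octa-1,6-dien-3-yl]-3,5-dihydroxy-4,6-bis(3-methylbut-2-enyl)cyclohexa-2,4-dien-1-one
Conditions: preparative SFC, amylose tris(3,5-dimethylphenylcarbamate) phase, CO2/i-PrOH, 0.1% HCO2H
Reagents that add atoms: none
Why: Chromatographic resolution of enantiomers on a polysaccharide phase, routine for enolic polyprenylated acylphloroglucinols once an acidic modifier suppresses tailing; the enantiomer to keep is identified by anomalous-dispersion X-ray analysis (S, Si) or circular dichroism, and the two quaternary centres cannot epimerise.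

Step 11
Reactants: 19 the enantiopure vinyl sulfone precursor; 8 prenyl bromide
Product: 22 (1S,5S,7S,8S)-3-[3,4-bis(triisopropylsilyloxy)benzoyl]-4-hydroxy-8-methyl-1,5,7-tris(3-methylbut-2-enyl)-8-(4-methylpent-3-enyl)-7-(phenylsulfonyl)bicyclo[3.3.1]non-3-ene-2,9-dione, via bicyclic C7-H sulfone 20 (not isolated), via dilithio dianion 21 (not isolated)
Conditions: DBU (0.3 equiv), THF, rt → 40 °C; then −78 °C, LiN(i-Pr)2 (2.4 equiv), DMPU; 8 (3 equiv), −78 °C; AcOH, −78 °C
Reagents that add atoms: none
Why: Substoichiometric DBU makes only the monoanion of 19, whose enolate carbon C5 adds to the unsubstituted vinyl sulfone terminus C6 (intramolecular Michael addition, 6-endo-trig, closing ring A: C1–C8–C7–C6–C5–C9), and proton transfer from the remaining enol to C7 turns the closure into a downhill isomerisation to 20, whereas excess strong base at this stage would favour the open dianion. The closest known reactions are the ring-closing Michael step of alkylative dearomatisation–annulation sequences on acylphloroglucinols and the alkylation of alpha-sulfonyl carbanions within dianions. C5 is fixed by the tether, since the chain on C1 can reach only one face of the planar enolate, and attack by oxygen at C6 gives a beta-(vinylogous acyloxy) sulfone that DBU eliminates again, so material drains to the carbon adduct. Two equivalents of LiN(i-Pr)2 then remove the enol proton and the exposed exo C7–H, and dianion 21 reacts with 8 at its most basic site, C7, from the open exo face (sulfonyl endo), a configuration that is erased in step 12. The lithium trione enolate is inert to 8 at −78 °C and its charge makes C5 a poor leaving group, so retro-Michael opening of 21 is held back as long as the mixture stays cold and is quenched cold.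

Step 12
Reactants: 22 the C7 prenylated bicyclic sulfone
Product: 23 (1S,5S,7S,8R)-3-[3,4-bis(triisopropylsilyloxy)benzoyl]-4-hydroxy-8-methyl-1,5,7-tris(3-methylbut-2-enyl)-8-(4-methylpent-3-enyl)bicyclo[3.3.1]non-3-ene-2,9-dione
Conditions: LiN(SiMe3)2 (1.0 equiv), THF, −78 °C; PhSH (20 equiv), HMPA, SmI2 (5 equiv), −78 → −30 °C; dilute HCl
Reagents that add atoms: none
Why: Reductive desulfonylation by single-electron transfer from SmI2–HMPA gives the tertiary C7 radical, which divalent samarium reduces only slowly, so excess PhSH delivers hydrogen faster than 5-exo closure onto the homoprenyl alkene and can do so only from the exo face because the C2–C3–C4 bridge covers the endo face, which turns the prenyl group endo (7S), while the lithium enolate formed first shields the aroyl trione from reduction.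

Step 13
Reactants: 23 the bis(triisopropylsilyl) ether of the target
Product: 24 (1S,5S,7S,8R)-3-(3,4-dihydroxybenzoyl)-4-hydroxy-8-methyl-1,5,7-tris(3-methylbut-2-enyl)-8-(4-methylpent-3-enyl)bicyclo[3.3.1]non-3-ene-2,9-dione
Conditions: Bu4NF (2.5 equiv), AcOH (2.5 equiv), THF, 0 °C, Ar
Reagents that add atoms: none
Why: Fluoride-induced cleavage of aryl silyl ethers, buffered with AcOH so that catechol and trione stay protonated (no base-promoted oxidation, no acid-promoted ring closure of the enol onto a prenyl group), with no stereocentre touched.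

Compound list
1 | phloroglucinol | Oc1cc(O)cc(O)c1 | starting material
2 | 1,3,5-tris(methoxymethoxy)benzene | COCOc1cc(OCOC)cc(OCOC)c1 | intermediate
3 | methyl 3,4-dihydroxybenzoate | COC(=O)c1ccc(O)c(O)c1 | starting material
4 | methyl 3,4-bis(triisopropylsilyloxy)benzoate | COC(=O)c1ccc(O[Si](C(C)C)(C(C)C)C(C)C)c(O[Si](C(C)C)(C(C)C)C(C)C)c1 | intermediate
5 | 2,4,6-tris(methoxymethoxy)phenyllithium | [Li]c1c(OCOC)cc(OCOC)cc1OCOC | intermediate
6 | [3,4-bis(triisopropylsilyloxy)phenyl][2,4,6-tris(methoxymethoxy)phenyl]methanone | COCOc1cc(OCOC)c(C(=O)c2ccc(O[Si](C(C)C)(C(C)C)C(C)C)c(O[Si](C(C)C)(C(C)C)C(C)C)c2)c(OCOC)c1 | intermediate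
7 | [3,4-bis(triisopropylsilyloxy)phenyl](2,4,6-trihydroxyphenyl)methanone | O=C(c1c(O)cc(O)cc1O)c2ccc(O[Si](C(C)C)(C(C)C)C(C)C)c(O[Si](C(C)C)(C(C)C)C(C)C)c2 | intermediate
8 | prenyl bromide (1-bromo-3-methylbut-2-ene) | CC(C)=CCBr | starting material
9 | [3,4-bis(triisopropylsilyloxy)phenyl][2,4,6-trihydroxy-3,5-bis(3-methylbut-2-enyl)phenyl]methanone | O=C(c1c(O)c(CC=C(C)C)c(O)c(CC=C(C)C)c1O)c2ccc(O[Si](C(C)C)(C(C)C)C(C)C)c(O[Si](C(C)C)(C(C)C)C(C)C)c2 | intermediate
10 | 6-methylhept-5-en-2-one | CC(=O)CCC=C(C)C | starting material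
11 | diethyl 6-methylhepta-1,5-dien-2-yl phosphate | C=C(CCC=C(C)C)OP(=O)(OCC)OCC | intermediate
12 | lithium 6-methylhept-5-en-1-ynide | [Li]C#CCCC=C(C)C | intermediate
13 | (6-methylhept-5-en-1-ynyl) phenyl sulfide | CC(C)=CCCC#CSc1ccccc1 | intermediate
14 | (6-methylhept-5-en-1-ynyl) phenyl sulfone | CC(C)=CCCC#CS(=O)(=O)c1ccccc1 | intermediate
15 | 2,6-dimethyl-1-(phenylsulfonyl)hepta-1,5-dien-1-ylmagnesium bromide, CH3 on C2 cis to Mg | Br[Mg]/C(S(=O)(=O)c1ccccc1)=C(\C)CCC=C(C)C | intermediate
16 | (Z)-3,7-dimethyl-2-(phenylsulfonyl)octa-2,6-dien-1-ol, CH3 on C3 cis to CH2OH | OC/C(S(=O)(=O)c1ccccc1)=C(\C)CCC=C(C)C | intermediate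
17 | [3,4-bis(triisopropylsilyloxy)phenyl]{4-[(Z)-3,7-dimethyl-2-(phenylsulfonyl)octa-2,6-dienyloxy]-2,6-dihydroxy-3,5-bis(3-methylbut-2-enyl)phenyl}methanone | O=C(c1c(O)c(CC=C(C)C)c(OC/C(S(=O)(=O)c3ccccc3)=C(\C)CCC=C(C)C)c(CC=C(C)C)c1O)c2ccc(O[Si](C(C)C)(C(C)C)C(C)C)c(O[Si](C(C)C)(C(C)C)C(C)C)c2 | intermediate
18 | racemate of 19 (both enantiomers written) | CC(C)=CCC[C@](C)(C(=C)S(=O)(=O)c2ccccc2)[C@]1(CC=C(C)C)C(=O)C(C(=O)c3ccc(O[Si](C(C)C)(C(C)C)C(C)C)c(O[Si](C(C)C)(C(C)C)C(C)C)c3)=C(O)C(CC=C(C)C)=C1O.CC(C)=CCC[C@@](C)(C(=C)S(=O)(=O)c2ccccc2)[C@@]1(CC=C(C)C)C(=O)C(C(=O)c3ccc(O[Si](C(C)C)(C(C)C)C(C)C)c(O[Si](C(C)C)(C(C)C)C(C)C)c3)=C(O)C(CC=C(C)C)=C1O | intermediate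
19 | key-step precursor: dearomatized acylphloroglucinol with prenyl and the C8 chain (CH3, homoprenyl, 1-(phenylsulfonyl)vinyl) on C1; C1 S, C8 S | CC(C)=CCC[C@](C)(C(=C)S(=O)(=O)c2ccccc2)[C@]1(CC=C(C)C)C(=O)C(C(=O)c3ccc(O[Si](C(C)C)(C(C)C)C(C)C)c(O[Si](C(C)C)(C(C)C)C(C)C)c3)=C(O)C(CC=C(C)C)=C1O | intermediate
20 | (1S,5S,7S,8S)-bicyclic C7–H sulfone, endo-sulfonyl epimer drawn (C7 configuration of no consequence) | CC(C)=CCC[C@]1(C)[C@@H](S(=O)(=O)c4ccccc4)C[C@]2(CC=C(C)C)C(=O)[C@@]1(CC=C(C)C)C(=O)C(C(=O)c3ccc(O[Si](C(C)C)(C(C)C)C(C)C)c(O[Si](C(C)C)(C(C)C)C(C)C)c3)=C2O | intermediate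
21 | dilithium salt of 20 (trione enolate and C7 sulfonyl carbanion) | [Li+].[Li+].CC(C)=CCC[C@]1(C)[C-](S(=O)(=O)c4ccccc4)C[C@]2(CC=C(C)C)C(=O)[C@@]1(CC=C(C)C)C(=O)C(C(=O)c3ccc(O[Si](C(C)C)(C(C)C)C(C)C)c(O[Si](C(C)C)(C(C)C)C(C)C)c3)=C2[O-] | intermediate
22 | key-step product: (1S,5S,7S,8S)-bicyclic core with exo prenyl and endo phenylsulfonyl on C7 | CC(C)=CCC[C@]1(C)[C@@](CC=C(C)C)(S(=O)(=O)c4ccccc4)C[C@]2(CC=C(C)C)C(=O)[C@@]1(CC=C(C)C)C(=O)C(C(=O)c3ccc(O[Si](C(C)C)(C(C)C)C(C)C)c(O[Si](C(C)C)(C(C)C)C(C)C)c3)=C2O | intermediate
23 | (1S,5S,7S,8R)-bis(triisopropylsilyl) ether of the target, C7 prenyl endo | CC(C)=CCC[C@]1(C)[C@@H](CC=C(C)C)C[C@]2(CC=C(C)C)C(=O)[C@@]1(CC=C(C)C)C(=O)C(C(=O)c3ccc(O[Si](C(C)C)(C(C)C)C(C)C)c(O[Si](C(C)C)(C(C)C)C(C)C)c3)=C2O | intermediate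
24 | (1S,5S,7S,8R)-3-(3,4-dihydroxybenzoyl)-4-hydroxy-8-methyl-1,5,7-tris(3-methylbut-2-enyl)-8-(4-methylpent-3-enyl)bicyclo[3.3.1]non-3-ene-2,9-dione | CC(C)=CCC[C@]1(C)[C@@H](CC=C(C)C)C[C@]2(CC=C(C)C)C(=O)[C@@]1(CC=C(C)C)C(=O)C(C(=O)c1ccc(O)c(O)c1)=C2O | target

Total step count: 13, resolution included.
Longest linear sequence: 9 steps (1, 3, 4, 8–13; the branch 5–7, 8–13 is equally long).

Steps most likely to fail

**Step 11.** Carbon–carbon bond formation at the crowded C7 carbanion, which is flanked by quaternary C8, may be slower than retro-Michael ring opening. The opened enolate would then be prenylated at C5. Fallback, from 19 to 22: only the DBU stage is run and 20 is isolated. Its dianion is made as before and trapped at −78 °C with allyl iodide, a smaller and faster electrophile, to give the C7-allyl sulfone F1. Cross metathesis of F1 with 2-methylbut-2-ene (second-generation Grubbs catalyst, CH2Cl2, 40 °C) turns the allyl into the prenyl group and delivers 22. The other trisubstituted alkenes should undergo at most degenerate exchange.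

**Step 12.** Hydrogen transfer to the tertiary C7 radical may lose against 5-exo ring closure onto the homoprenyl alkene, or electron transfer to the C9 ketone may compete. Fallback, from 22 to 23: reductive lithiation replaces radical trapping. The lithium enolate of 22 (LiN(SiMe3)2, THF, −78 °C) is titrated with LiC10H8 (lithium naphthalenide) at −78 °C. The second electron transfer from the arene radical anion should be far faster than any ring closure at this temperature. The tertiary carbanion is protonated from the exo face by the HN(SiMe3)2 already present. The sulfone is the most easily reduced group and should be consumed before the ketone. This path makes no new compound F0.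

**Step 9.** The crowded C1–C8 bond may form reversibly, or the sulfonylallyl unit may move on to C3 by a Cope shift on prolonged heating. Fallback, from 17 to 20: the rearrangement is run in the presence of DBU (0.2 equiv, held as its phenoxide salt; toluene, 110 °C). The first-formed enolate is then drained at once by the Michael ring closure, which removes the 1,5-diene needed for reversal or onward shift. This gives the racemic bicyclic C7–H sulfone F2, which is resolved on the same chiral phase to 20. Compound 20 enters the second stage of step 11 (LiN(i-Pr)2, 8).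

Further compounds
F1 | step 11 | (1S,5S,7S,8S)-C7-allyl analogue of 22 (exo allyl, endo phenylsulfonyl) | CC(C)=CCC[C@]1(C)[C@@](CC=C)(S(=O)(=O)c4ccccc4)C[C@]2(CC=C(C)C)C(=O)[C@@]1(CC=C(C)C)C(=O)C(C(=O)c3ccc(O[Si](C(C)C)(C(C)C)C(C)C)c(O[Si](C(C)C)(C(C)C)C(C)C)c3)=C2O
F0 | step 12 | none | none
F2 | step 9 | racemate of 20 (both enantiomers written) | CC(C)=CCC[C@]1(C)[C@@H](S(=O)(=O)c4ccccc4)C[C@]2(CC=C(C)C)C(=O)[C@@]1(CC=C(C)C)C(=O)C(C(=O)c3ccc(O[Si](C(C)C)(C(C)C)C(C)C)c(O[Si](C(C)C)(C(C)C)C(C)C)c3)=C2O.CC(C)=CCC[C@@]1(C)[C@H](S(=O)(=O)c4ccccc4)C[C@@]2(CC=C(C)C)C(=O)[C@]1(CC=C(C)C)C(=O)C(C(=O)c3ccc(O[Si](C(C)C)(C(C)C)C(C)C)c(O[Si](C(C)C)(C(C)C)C(C)C)c3)=C2O
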